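Locants: lactone ring O1, C2(=O), C3=C4, C5, C6. Side chain C1'=C2' (Z), C3'H2, C4'(OH), C5', C6'(OH), C7', C8'(OAc), C9', C10'-Ph.
Cuts, in order: C2=O goes back to a 2-methoxy-5,6-dihydro-2H-pyran (lactol ether), and the 8'-acetate/4',6'-diol to a triol carrying one movable acetonide. Next, C3'–C2' is cut together with C4'–O. Last come C5'–C6' (allyl transfer) on the left, and O1–C2 plus C5–C6 (hetero-Diels–Alder) on the right.
Enabling feature: in the array O–C4'H–C3'H2–C2'H=C1'H(Z)–C6 the carbinol carbon lies directly beside the methylene bonded to the vinyl carbon. This is the retron of a vicinal bis(boronate) from a terminal C3'=C4' alkene: the primary C3'–B bond couples with a (Z)-bromoalkene and the secondary C4'–B bond becomes C4'–OH.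
Forward: the C6'–C10' diol takes up allyl and is closed to the trans-dioxane 7. The pyran ring arises by [4+2] and is carried on to the (Z)-bromoalkene 13. Alkene 7, B2pin2 and 13 are joined in one flask, then the dioxane ring moves from O6'/O8' to O4'/O6', followed by acetylation, hydrolysis and lactol oxidation.
Stereochemistry: C8' from Noyori hydrogenation, C6' from catalyst-controlled Ir allylation, C4' from ligand-controlled Pt diboration, C6 from a Cr(III)-catalysed hetero-Diels–Alder reaction. The Z geometry comes from syn-hydroboration/protonolysis of a bromoalkyne and a stereoretentive coupling.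
The acetate is placed by a dynamic step: the anti (twist-boat) 6',8'-acetonide drains into the syn (chair) 4',6'-acetonide, which frees O8' alone.

Key step: step 8

Assumption: the antipode named for each chiral ligand in steps 3, 5 and 8 is the one taken to attack the prochiral face stated in the Why line. Both antipodes are available, so a reversed sense would change only the ligand label.

Step 1
Reactants: 1 ethyl 3-oxo-5-phenylpentanoate
Product: 2 ethyl (3R)-3-hydroxy-5-phenylpentanoate
Conditions: H2 (50 atm), RuCl2[(R)-BINAP] (0.2 mol %), EtOH, 50 °C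
Reagents that add atoms: none
Why: Noyori asymmetric hydrogenation of a beta-keto ester, in which chelation of the ester carbonyl to the (R)-BINAP–Ru hydride fixes the ketone face and sets C8' as R.

Step 2
Reactants: 2 ethyl (3R)-3-hydroxy-5-phenylpentanoate
Product: 3 (3R)-5-phenylpentane-1,3-diol
Conditions: LiAlH4, THF, 0 °C to rt
Reagents that add atoms: none
Why: Standard hydride reduction of an ester to the primary alcohol, which leaves the C8' carbinol untouched.

Step 3
Reactants: 3 (3R)-5-phenylpentane-1,3-diol; 4 allyl acetate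
Product: 6 (3R,5R)-1-phenyloct-7-ene-3,5-diol, via hydroxy aldehyde 5 (not isolated)
Conditions: cyclometallated pi-allyl-Ir(III) C,O-benzoate of (R)-Cl,MeO-BIPHEP and 4-cyano-3-nitrobenzoic acid (5 mol %), Cs2CO3 (20 mol %), THF, 100 °C, sealed tube
Reagents that add atoms: none
Why: Krische allylation (transfer-hydrogenative carbonyl allylation) of an unprotected 1,3-diol, in which only the primary alcohol is dehydrogenated to aldehyde 5 and the chiral allyl-iridium adds to its Re face through a closed chair transition state, so that C6' is set R (anti to C8') under catalyst control.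

Step 4
Reactants: 6 (3R,5R)-1-phenyloct-7-ene-3,5-diol
Product: 7 (4R,6R)-2,2-dimethyl-4-(2-phenylethyl)-6-(prop-2-en-1-yl)-1,3-dioxane
Conditions: 2,2-dimethoxypropane, PPTS (cat.), CH2Cl2, rt
Reagents that add atoms: 2,2-dimethoxypropane COC(C)(C)OC
Why: Acid-catalysed transketalisation closes the only possible six-membered acetonide and masks both hydroxyl groups against the base and the boron chemistry of step 8.

Step 5
Reactants: 8 (E)-1-methoxybuta-1,3-diene; 9 3-(trimethylsilyl)prop-2-ynal
Product: 10 (2R,6S)-2-methoxy-6-[(trimethylsilyl)ethynyl]-5,6-dihydro-2H-pyran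
Conditions: tridentate Schiff-base Cr(III)Cl catalyst from (1S,2R)-1-aminoindan-2-ol and 3-(1-adamantyl)-5-methylsalicylaldehyde (3 mol %), 4 Å MS, neat, 0 °C to rt
Reagents that add atoms: none
Why: Catalytic enantioselective hetero-Diels–Alder reaction of an ynal bound to the chiral Cr(III) Lewis acid, in which the diene terminus attacks the Si face of the aldehyde (sets C6 as S), the endo mode gives the cis-2,6 adduct, and the whole lactone skeleton is delivered at the lactol-ether oxidation level.

Step 6
Reactants: 10 (2R,6S)-2-methoxy-6-[(trimethylsilyl)ethynyl]-5,6-dihydro-2H-pyran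
Product: 11 (2R,6S)-6-(bromoethynyl)-2-methoxy-5,6-dihydro-2H-pyran
Conditions: NBS, AgNO3 (10 mol %), acetone, rt, dark
Reagents that add atoms: N-bromosuccinimide O=C1CCC(=O)N1Br
Why: Silver-catalysed bromodesilylation of a silylalkyne through the silver acetylide, which is faster than any attack of NBS on the ring alkene deactivated by its allylic acetal.

Step 7
Reactants: 11 (2R,6S)-6-(bromoethynyl)-2-methoxy-5,6-dihydro-2H-pyran
Product: 13 (2R,6S)-6-[(Z)-2-bromoethenyl]-2-methoxy-5,6-dihydro-2H-pyran, via alpha-bromoalkenylborane 12 (not isolated)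
Conditions: Cy2BH (from BH3·SMe2 and cyclohexene), THF, 0 °C to rt; then AcOH (4 equiv), 0 °C to rt
Reagents that add atoms: none
Why: Syn-hydroboration of a 1-bromoalkyne places boron on the bromine-bearing carbon and protonolysis of the C–B bond proceeds with retention, which fixes the Z geometry, while the hindered borane ignores the 1,2-disubstituted ring alkene.

Step 8
Reactants: 7 (4R,6R)-2,2-dimethyl-4-(2-phenylethyl)-6-(prop-2-en-1-yl)-1,3-dioxane; 13 (2R,6S)-6-[(Z)-2-bromoethenyl]-2-methoxy-5,6-dihydro-2H-pyran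
Product: 16 (2R,4Z)-1-[(4R,6R)-2,2-dimethyl-6-(2-phenylethyl)-1,3-dioxan-4-yl]-5-[(2S,6R)-6-methoxy-3,6-dihydro-2H-pyran-2-yl]pent-4-en-2-ol, via bis(boronate) 14 (not isolated), via secondary boronate 15 (not isolated)
Conditions: B2pin2 (1.05 equiv), Pt(dba)3 (3 mol %), (R,R)-3,5-diisopropylphenyl-TADDOL phenylphosphonite (3.6 mol %), THF, 60 °C; then 13, Pd(OAc)2/RuPhos (2.5 mol %), KOH (3 equiv), THF/H2O 10:1, 70 °C; then 3 M NaOH, 30 % H2O2, 0 °C to rt
Reagents that add atoms: bis(pinacolato)diboron CC1(C)OB(OC1(C)C)B1OC(C)(C)C(C)(C)O1 (its boron stays only in 14 and 15); hydrogen peroxide OO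
Why: Pt(0) inserts into the B–B bond and delivers both boryl groups syn to the terminal C3'=C4' alkene of 7; the TADDOL-phosphonite ligand directs them to the Re face of C4', so the only new stereocentre (C4') is set by the catalyst, the homoallylic C6' centre being too remote to override it. In the same flask Pd(0)/RuPhos adds to the C–Br bond of 13 with retention, the hydroxide-activated bis(boronate) 14 transmetalates through its primary C3'–B bond only, and reductive elimination forms C3'–C2' to give 15. Alkaline peroxide then turns the remaining secondary C4'–B bond into C4'–OH by 1,2-migration with retention. The closest known reaction type is the single-flask enantioselective diboration/Suzuki–Miyaura coupling/oxidation cascade of 1-alkenes with aryl and alkenyl halides, which yields homoallylic alcohols; no ring is closed. Site selectivity rests on the lower steric demand of the CH2–B terminus and on its activation by the neighbouring boronate, Z geometry on stereoretentive oxidative addition and reductive elimination at sp2 carbon, and chemoselectivity in the Pt stage on the fact that 13, added only afterwards, has no terminal alkene. The substrates are built for aqueous KOH and peroxide: the lactone is held as its methyl lactol ether, O6' and O8' as an acetonide (a free C6'-OH would steer the coupling to the secondary boronate), and no ester is present yet.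

Step 9
Reactants: 16 (2R,4Z)-1-[(4R,6R)-2,2-dimethyl-6-(2-phenylethyl)-1,3-dioxan-4-yl]-5-[(2S,6R)-6-methoxy-3,6-dihydro-2H-pyran-2-yl]pent-4-en-2-ol
Product: 17 (2R)-1-[(4S,6R)-6-{(2Z)-3-[(2S,6R)-6-methoxy-3,6-dihydro-2H-pyran-2-yl]prop-2-en-1-yl}-2,2-dimethyl-1,3-dioxan-4-yl]-4-phenylbutan-2-ol
Conditions: PPTS (10 mol %), dry acetone, 40 °C, to equilibrium
Reagents that add atoms: none
Why: Acid-catalysed acetonide migration under thermodynamic control, in which reversible opening to the O6'-bound oxocarbenium ion lets the free C4'-OH compete with O8', and the cis-4,6-disubstituted chair dioxane of the syn pair lies below the trans (twist-boat) dioxane of the anti pair, so the mixture should drain to 17 without touching a stereocentre.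

Step 10
Reactants: 17 (2R)-1-[(4S,6R)-6-{(2Z)-3-[(2S,6R)-6-methoxy-3,6-dihydro-2H-pyran-2-yl]prop-2-en-1-yl}-2,2-dimethyl-1,3-dioxan-4-yl]-4-phenylbutan-2-ol
Product: 18 (2R)-1-[(4R,6R)-6-{(2Z)-3-[(2S,6R)-6-methoxy-3,6-dihydro-2H-pyran-2-yl]prop-2-en-1-yl}-2,2-dimethyl-1,3-dioxan-4-yl]-4-phenylbutan-2-yl acetate
Conditions: Ac2O, pyridine, DMAP (cat.), CH2Cl2, rt
Reagents that add atoms: acetic anhydride CC(=O)OC(C)=O
Why: DMAP-catalysed acylation of the only free hydroxyl group (O8') with retention at C8'.

Step 11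
Reactants: 18 (2R)-1-[(4R,6R)-6-{(2Z)-3-[(2S,6R)-6-methoxy-3,6-dihydro-2H-pyran-2-yl]prop-2-en-1-yl}-2,2-dimethyl-1,3-dioxan-4-yl]-4-phenylbutan-2-yl acetate
Product: 19 (3R,5R,7R,9Z)-5,7-dihydroxy-10-[(2S)-6-hydroxy-3,6-dihydro-2H-pyran-2-yl]-1-phenyldec-9-en-3-yl acetate (lactol, both anomers)
Conditions: AcOH/THF/H2O 3:1:1, 40 °C
Reagents that add atoms: water O
Why: Mild aqueous acid hydrolyses the isopropylidene ketal and the allylic methyl acetal (through an allyl-stabilised oxocarbenium ion), whereas the secondary acetate is inert at this acidity.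

Step 12
Reactants: 19 (3R,5R,7R,9Z)-5,7-dihydroxy-10-[(2S)-6-hydroxy-3,6-dihydro-2H-pyran-2-yl]-1-phenyldec-9-en-3-yl acetate
Product: 20 (6S)-6-[(1Z,4R,6R,8R)-8-acetoxy-4,6-dihydroxy-10-phenyldec-1-en-1-yl]-5,6-dihydro-2H-pyran-2-one
Conditions: activated MnO2 (20 equiv), CH2Cl2, rt
Reagents that add atoms: none
Why: MnO2 oxidation of an allylic lactol to the unsaturated lactone, selective because only the C2 carbinol is allylic (to C3=C4) while the C4' and C6' alcohols are isolated secondary alcohols that this reagent leaves alone.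

Compound list
1 | ethyl 3-oxo-5-phenylpentanoate | CCOC(=O)CC(=O)CCc1ccccc1 | starting material
2 | ethyl (3R)-3-hydroxy-5-phenylpentanoate | O[C@H](CCc1ccccc1)CC(=O)OCC | intermediate
3 | (3R)-5-phenylpentane-1,3-diol | O[C@H](CCc1ccccc1)CCO | intermediate
4 | allyl acetate | C=CCOC(C)=O | starting material
5 | (3R)-3-hydroxy-5-phenylpentanal (not isolated) | O[C@H](CCc1ccccc1)CC=O | intermediate
6 | (3R,5R)-1-phenyloct-7-ene-3,5-diol (anti diol) | O[C@H](CCc1ccccc1)C[C@H](O)CC=C | intermediate
7 | (4R,6R)-2,2-dimethyl-4-(2-phenylethyl)-6-(prop-2-en-1-yl)-1,3-dioxane (trans, 6',8'-acetonide) | CC1(C)O[C@H](CCc2ccccc2)C[C@@H](CC=C)O1 | intermediate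
8 | (E)-1-methoxybuta-1,3-diene | CO/C=C/C=C | starting material
9 | 3-(trimethylsilyl)prop-2-ynal | C[Si](C)(C)C#CC=O | starting material
10 | (2R,6S)-2-methoxy-6-[(trimethylsilyl)ethynyl]-5,6-dihydro-2H-pyran (cis) | C[Si](C)(C)C#C[C@@H]1CC=C[C@H](OC)O1 | intermediate
11 | (2R,6S)-6-(bromoethynyl)-2-methoxy-5,6-dihydro-2H-pyran | BrC#C[C@@H]1CC=C[C@H](OC)O1 | intermediate
12 | {(Z)-1-bromo-2-[(2S,6R)-6-methoxy-3,6-dihydro-2H-pyran-2-yl]ethenyl}dicyclohexylborane (not isolated) | Br/C(B(C1CCCCC1)C2CCCCC2)=C\[C@@H]3CC=C[C@H](OC)O3 | intermediate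
13 | (2R,6S)-6-[(Z)-2-bromoethenyl]-2-methoxy-5,6-dihydro-2H-pyran | Br/C=C\[C@@H]1CC=C[C@H](OC)O1 | intermediate
14 | (4R,6R)-4-[(2R)-2,3-bis(4,4,5,5-tetramethyl-1,3,2-dioxaborolan-2-yl)propyl]-2,2-dimethyl-6-(2-phenylethyl)-1,3-dioxane (not isolated) | CC1(C)O[C@H](CCc2ccccc2)C[C@@H](C[C@H](B2OC(C)(C)C(C)(C)O2)CB2OC(C)(C)C(C)(C)O2)O1 | intermediate
15 | (4R,6R)-4-{(2R,4Z)-5-[(2S,6R)-6-methoxy-3,6-dihydro-2H-pyran-2-yl]-2-(4,4,5,5-tetramethyl-1,3,2-dioxaborolan-2-yl)pent-4-en-1-yl}-2,2-dimethyl-6-(2-phenylethyl)-1,3-dioxane (not isolated) | CC1(C)O[C@H](CCc2ccccc2)C[C@@H](C[C@H](B2OC(C)(C)C(C)(C)O2)C/C=C\[C@@H]2CC=C[C@H](OC)O2)O1 | intermediate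
16 | (2R,4Z)-1-[(4R,6R)-2,2-dimethyl-6-(2-phenylethyl)-1,3-dioxan-4-yl]-5-[(2S,6R)-6-methoxy-3,6-dihydro-2H-pyran-2-yl]pent-4-en-2-ol | CC1(C)O[C@H](CCc2ccccc2)C[C@@H](C[C@H](O)C/C=C\[C@@H]2CC=C[C@H](OC)O2)O1 | intermediate
17 | (2R)-1-[(4S,6R)-6-{(2Z)-3-[(2S,6R)-6-methoxy-3,6-dihydro-2H-pyran-2-yl]prop-2-en-1-yl}-2,2-dimethyl-1,3-dioxan-4-yl]-4-phenylbutan-2-ol (cis-dioxane, 4',6'-acetonide) | O[C@H](CCc1ccccc1)C[C@H]1C[C@@H](C/C=C\[C@@H]2CC=C[C@H](OC)O2)OC(C)(C)O1 | intermediate
18 | (2R)-1-[(4R,6R)-6-{(2Z)-3-[(2S,6R)-6-methoxy-3,6-dihydro-2H-pyran-2-yl]prop-2-en-1-yl}-2,2-dimethyl-1,3-dioxan-4-yl]-4-phenylbutan-2-yl acetate | CC(=O)O[C@H](CCc1ccccc1)C[C@H]1C[C@@H](C/C=C\[C@@H]2CC=C[C@H](OC)O2)OC(C)(C)O1 | intermediate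
19 | (3R,5R,7R,9Z)-5,7-dihydroxy-10-[(2S)-6-hydroxy-3,6-dihydro-2H-pyran-2-yl]-1-phenyldec-9-en-3-yl acetate (lactol, both anomers) | CC(=O)O[C@H](CCc1ccccc1)C[C@H](O)C[C@H](O)C/C=C\[C@@H]1CC=CC(O)O1 | intermediate
20 | (6S)-6-[(1Z,4R,6R,8R)-8-acetoxy-4,6-dihydroxy-10-phenyldec-1-en-1-yl]-5,6-dihydro-2H-pyran-2-one | CC(=O)O[C@H](CCc1ccccc1)C[C@H](O)C[C@H](O)C/C=C\[C@@H]1CC=CC(=O)O1 | target

Total step count: 12. Longest linear sequence: 9 steps (1–4, then 8–12). The right-hand branch (5–7) joins at step 8.

Steps most likely to fail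

Step 8. The diboration may show poor facial selectivity against the resident C6' centre. In the palladium stage the secondary boronate may transfer instead of the primary one, protodeboronation may compete, or 13 may lose HBr to the base. The fallback sets out from 7 and 10 and comes back at 16. It makes the same C3'–C2' bond by acetylide opening of a terminal epoxide.
- Alkene 7 is epoxidised (mCPBA, CH2Cl2) to the C4'-epimeric 3',4'-epoxide mixture F1.
- Hydrolytic kinetic resolution with a chiral (salen)Co(III) acetate and 0.5 equiv of water leaves the 3',4'-epoxide with the C4'–O bond oriented as in the target F2. It converts the unwanted epimer into the 3',4'-diol F3, which is removed by chromatography.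
- Adduct 10 is desilylated (K2CO3, MeOH) to the terminal alkyne F4.
- The lithium acetylide of F4 (n-BuLi, THF/DMPU, no Lewis acid, so the allylic acetal is spared) opens F2 at C3' to the 1',2'-alkynol F5.
- Lindlar semihydrogenation of F5 (H2, Pd/CaCO3/Pb, quinoline) gives 16.

Step 9. The equilibration may stop short of full conversion. The acid it needs may also ionise the allylic methyl acetal and let it exchange with the free hydroxyl groups. The fallback sets out from 16 and comes back at 19. It replaces the equilibrium by a regiospecific oxidative acetal closure.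
- The C4'-OH of 16 is benzylated (NaH, PMBCl, TBAI, THF) to the 4'-O-PMB ether F6.
- The strained anti acetonide is removed in methanol (PPTS, rt), where exchange at the methyl acetal is degenerate. This gives the 6',8'-diol F7.
- DDQ under anhydrous conditions (4 Å MS, CH2Cl2, 0 °C) oxidises the PMB ether to its oxocarbenium ion. Only the 1,3-related C6'-OH can trap it, giving the 4',6'-p-methoxybenzylidene acetal F8 with O8' free.
- Acetylation (Ac2O, pyridine, DMAP) gives the 8'-acetate F9.
- The aqueous acid of step 11 cleaves both acetals of F9 to 19.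

Step 11. The acidity and time needed to open the syn acetonide expose the liberated lactol. It may ring-open and isomerise to the E-enal, and the acetyl group may migrate from O8' to O6'. The later oxidation then has to discriminate three carbinols. The fallback sets out from 18 and comes back at 20. It changes the order of events so that the oxidation is run with no free alcohol and the diol is released last.
- Only the allylic methyl acetal of 18 is hydrolysed (PPTS, acetone/H2O, rt, the acetone also holding the ketal in place). This gives the acetonide-protected lactol F10.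
- F10 is oxidised (MnO2, or TEMPO/PhI(OAc)2) to the acetonide-protected lactone F11.
- The acetonide of F11 is cleaved on the robust lactone (80 % aq. AcOH, rt to 40 °C) to give 20.

Further compounds
F1 | step 8 | 3',4'-epoxide of 7, mixture of C4' epimers | CC1(C)O[C@H](CCc2ccccc2)C[C@@H](CC2CO2)O1
F2 | step 8 | 3',4'-epoxide of 7 with the C4'–O bond oriented as in the target | CC1(C)O[C@H](CCc2ccccc2)C[C@@H](C[C@H]2CO2)O1
F3 | step 8 | 3',4'-diol from the unwanted epoxide epimer | CC1(C)O[C@H](CCc2ccccc2)C[C@@H](C[C@@H](O)CO)O1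
F4 | step 8 | (2R,6S)-6-ethynyl-2-methoxy-5,6-dihydro-2H-pyran | C#C[C@@H]1CC=C[C@H](OC)O1
F5 | step 8 | 1',2'-alkyne analogue of 16 | CC1(C)O[C@H](CCc2ccccc2)C[C@@H](C[C@H](O)CC#C[C@@H]2CC=C[C@H](OC)O2)O1
F6 | step 9 | 4'-O-(4-methoxybenzyl) ether of 16 | CC1(C)O[C@H](CCc2ccccc2)C[C@@H](C[C@H](OCc2ccc(OC)cc2)C/C=C\[C@@H]2CC=C[C@H](OC)O2)O1
F7 | step 9 | 6',8'-diol with 4'-O-PMB ether and methyl lactol ether | O[C@H](CCc1ccccc1)C[C@H](O)C[C@H](OCc1ccc(OC)cc1)C/C=C\[C@@H]1CC=C[C@H](OC)O1
F8 | step 9 | 4',6'-(4-methoxybenzylidene) acetal (all-equatorial) with free 8'-OH | O[C@H](CCc1ccccc1)C[C@H]1C[C@@H](C/C=C\[C@@H]2CC=C[C@H](OC)O2)O[C@@H](c2ccc(OC)cc2)O1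
F9 | step 9 | 8'-acetate of F8 | CC(=O)O[C@H](CCc1ccccc1)C[C@H]1C[C@@H](C/C=C\[C@@H]2CC=C[C@H](OC)O2)O[C@@H](c2ccc(OC)cc2)O1
F10 | step 11 | lactol of 18 with the 4',6'-acetonide kept (both anomers) | CC(=O)O[C@H](CCc1ccccc1)C[C@H]1C[C@@H](C/C=C\[C@@H]2CC=CC(O)O2)OC(C)(C)O1
F11 | step 11 | 4',6'-acetonide of the target lactone | CC(=O)O[C@H](CCc1ccccc1)C[C@H]1C[C@@H](C/C=C\[C@@H]2CC=CC(=O)O2)OC(C)(C)O1
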